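Ochre, with 2.3 mM of free catalyst against 4.9 mM of impurity, stood at 1.0% target after 48.0 h, but amber, with 7.3 mM, reached 32.5%.

in all of them: reagent 0.135 M; impurity 4.9 mM
- ochre: substrate 0.15 M (fed, over 12 h); free catalyst 2.3 mM; run made earlier
- amber: substrate 0.15 M (fed, over 12 h); free catalyst 7.3 mM; run made earlier
- Sunday's: substrate 0.15 M; free catalyst 2.0 mM; everything together at the start; time 3.0 d
- Wednesday's: substrate 0.15 M (fed, over 12 h); free catalyst 6.0 mM; time 3.0 d

| run | time / h | target / % | substrate / % |
|---|---|---|---|
| ochre | 4.00 | 0 | 32.0 |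
| ochre | 6.00 | 0 | 48.4 |
| ochre | 12.0 | 2.0 | 99.7 |
| ochre | 20.0 | 0.5 | 97.4 |
| ochre | 30.0 | 1.9 | 100.5 |
| ochre | 48.0 | 1.0 | 98.2 |
| amber | 4.00 | 1.0 | 32.2 |
| amber | 6.00 | 3.8 | 47.1 |
| amber | 12.0 | 8.3 | 91.1 |
| amber | 20.0 | 10.4 | 85.6 |
| amber | 30.0 | 20.0 | 78.7 |
| amber | 48.0 | 32.5 | 66.7 |

(readings scatter by 1 percentage point)

- percentages count the whole charge, also what has not yet gone in

* which one finishes higher in amount of target, in percent of the substrate charged ("neither" within 2 percentage points) (Sunday's / Wednesday's / neither)
* amount of target at the end, in percent of the substrate charged, Sunday's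
* amount of target at the end, in percent of the substrate charged, Wednesday's

I read those two runs as a titration and kept a ledger. I assumed that one impurity takes one free catalyst to spent catalyst, though the readings place the threshold merely somewhere between the two catalyst charges.

Amber: 7.3 mM − 4.9 mM = 2.40 mM

Wednesday's: 6.0 mM − 4.9 mM = 1.10 mM

Sunday's: 2.0 mM against 4.9 mM, impurity ahead by 2.90 mM

Wednesday's 1.10 mM is its surviving catalyst, the free catalyst charged minus the impurity charged. In Wednesday's the impurity is the limiting reagent of this titration, so the books put 81.7% of the catalyst in spent catalyst. In Sunday's the catalyst is limiting, so they put 100% there and leave 59.2% of the impurity.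

Then I let target scale with surviving catalyst. Amber gained 24 percentage points from 12.0 h to 48.0 h. Wednesday's has 0.458 of amber's surviving catalyst.

Wednesday's target ≈ 0.458 × (8.3% + 24 points × 60.0 h / 36.0 h) = 22.3%

Sunday's has no surviving catalyst, so I put its target near ochre's 1.0%.

The forecast said Wednesday's, with 0.5% and 25%, holding that “the 4.9 mM impurity probably kills catalyst about 1:1”; its Wednesday's figure stood above my 22.3%.

The flask gave 3.68% for Sunday's and 25.1% for Wednesday's, so Wednesday's finished higher. My Wednesday's figure was 2.8 points low, and my Sunday's figure, ochre's 1.0%, was 2.7 points low. Sunday's kept 59% of its impurity against my 59.2%.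

    catalyst intermediate B ⇌ by-product + catalyst intermediate C (K = 0.0730 M, k = 0.730 h⁻¹)
    substrate + free catalyst ⇌ catalyst intermediate A (K = 16.0 M⁻¹, k = 21.0 M⁻¹ h⁻¹)
    catalyst intermediate C → free catalyst + target (k = 110 h⁻¹)
    free catalyst + impurity → spent catalyst (k = 210 M⁻¹ h⁻¹)
    reagent + catalyst intermediate A → catalyst intermediate B (k = 25.0 M⁻¹ h⁻¹)

At 1.34 d in Wednesday's, free catalyst entered catalyst intermediate A 130 times as fast as it fell to spent catalyst, counting the forward step alone. By 3.00 d spent catalyst stood at 81.5% of the catalyst charged, against the ledger's 81.7%, and impurity stood at 0.186% of its charge. The neighbour of Wednesday's charged with 0.024 M of free catalyst has a surviving catalyst of 19.1 mM, so the ledger puts its spent catalyst at 20.4%; at 3.00 d that flask shows 20.4%, with target at 89.7%.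

All runs stem from a simulated flask with constants of no real substance, and the scatter is random.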